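## Retrosynthetic overview
1. Target 16 comes from diketone 10. C3–OH is set by hydride attack from the α face, C4 stays as the equatorial epimer, and the two O‑acylations and ester cleavage follow.
2. Diketone 10 comes from the acyclic furyl dienone 7 by an intramolecular furan Diels–Alder reaction. The C10–C5 and C3–C4 bonds form together, so rings A and B close in the same operation.
3. In the same flask the oxa‑bridge is eliminated to give C9=C10. The resulting allylic alcohol is then isomerised to the C3 ketone with saturated C1–C2.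
4. Dienone 7 comes from Stille acylation of the (Z)‑alkenylstannane 4 with 2‑furylacetyl chloride. Stannane 4 comes from OH‑directed trans‑hydrostannation of 3.
5. Alcohol 3 comes from catalytic asymmetric alkynylation of pyruvate 1 with enyne 2, which sets C11. The side‑chain stereocentre is bought with acid 13.

Assumption: eremophilane numbering is used (ring A = C1–C5 and C10, ring B = C5–C10, C14 on C5, C15 on C4, C11–C13 on C7, β = the face of C14), and 1, 2, 5 and 13 are taken as catalogue compounds.

## Route

Step 1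
Reactants: 1 tert-butyl pyruvate; 2 (E)-3-methylpent-3-en-1-yne
Product: 3 tert-butyl (2R,5E)-2-hydroxy-2,5-dimethylhept-5-en-3-ynoate
Conditions: Zn(OTf)2 (20 mol %), chiral β-amino alcohol ligand (22 mol %, the enantiomer that gives Re-face attack), Et3N (30 mol %), toluene, 60 °C
Reagents that add atoms: none
Why: This is a catalytic asymmetric alkynylation of an α-keto ester, in which the zinc acetylide adds to the Re face of the ligand-bound chelated keto ester and so sets C11 as R.

Step 2
Reactants: 3 tert-butyl (2R,5E)-2-hydroxy-2,5-dimethylhept-5-en-3-ynoate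
Product: 4 tert-butyl (2S,3Z,5E)-2-hydroxy-2,5-dimethyl-3-(tributylstannyl)hepta-3,5-dienoate
Conditions: [Cp*RuCl]4 (2.5 mol %), Bu3SnH (1.1 equiv), CH2Cl2, rt
Reagents that add atoms: tributyltin hydride, CCCC[SnH](CCCC)CCCC
Why: In this hydroxyl-directed Ru-catalysed trans-hydrostannation the OH···Cl–Ru hydrogen bond places tin on the carbon next to the carbinol and H trans to it, so the dienyl carbon C5 ends cis to tin; no stereocentre is formed, and the C2 descriptor changes to S only because tin raises the priority of C3.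

Step 3
Reactants: 4 tert-butyl (2S,3Z,5E)-2-hydroxy-2,5-dimethyl-3-(tributylstannyl)hepta-3,5-dienoate; 5 2-(furan-2-yl)acetic acid
Product: 7 tert-butyl (2R,3Z,5E)-3-[2-(furan-2-yl)acetyl]-2-hydroxy-2,5-dimethylhepta-3,5-dienoate, via 2-(furan-2-yl)acetyl chloride 6 (not isolated)
Conditions: 5, (COCl)2, cat. DMF, CH2Cl2, 0 °C to rt, evaporate; then 4, Pd2(dba)3 (2.5 mol %), AsPh3 (10 mol %), CuI (10 mol %), NMP, rt to 45 °C, no base
Reagents that add atoms: oxalyl chloride, O=C(Cl)C(Cl)=O
Why: Stille acylation of an alkenylstannane with an acid chloride keeps the alkene geometry, so the new ketone carbon C8 is cis to C5 as ring B needs, and the base-free medium avoids ketene formation and leaves C11 untouched.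

Step 4
Reactants: 7 tert-butyl (2R,3Z,5E)-3-[2-(furan-2-yl)acetyl]-2-hydroxy-2,5-dimethylhepta-3,5-dienoate
Product: 10 tert-butyl (4R,5R,11R)-11-hydroxy-3,8-dioxoeremophila-6,9-dien-12-oate, via oxanorbornene cycloadduct 8 (not isolated), via 3-hydroxy trienone 9 (not isolated)
Conditions: confined chiral imidodiphosphorimidate (IDPi) Brønsted acid (5 mol %, enantiomer chosen for 5R), CH2Cl2, 0 °C to rt; then DBU (1.5 equiv), rt, same flask
Reagents that add atoms: none
Why: Proposed new method: protonation of the dienone gives a hydroxypentadienyl cation with charge at C4 whose chiral counter-anion blocks one face, so the furan adds suprafacially (C3–C4 and C10–C5, tether exo, the E-tiglyl unit giving cis C14/C15) and sets C5 as R while both carbocycles close; the reversible cycloaddition is drained by ionisation of the C10–O bridge and loss of H9 inside the same ion pair to give 9, and DBU then shifts the ε-hydroxy dienone to the 3-ketone 10 with C4 kept as the equatorial β-methyl epimer; the closest known reaction types are acid-promoted intramolecular Diels–Alder reactions of furyl enones, chiral Brønsted-acid-catalysed Diels–Alder reactions of enones, β-elimination of oxanorbornenes and the base-induced γ-hydroxy enone to 1,4-diketone isomerisation.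

Step 5
Reactants: 10 tert-butyl (4R,5R,11R)-11-hydroxy-3,8-dioxoeremophila-6,9-dien-12-oate
Product: 11 tert-butyl (3S,4R,5R,11R)-3,11-dihydroxy-8-oxoeremophila-6,9-dien-12-oate
Conditions: L-Selectride (1.1 equiv), THF, −78 °C; water work-up
Reagents that add atoms: none
Why: In this bulky-hydride ketone reduction the β face of C3 is closed by the syn-axial C14 methyl, so hydride enters from the α (equatorial) side and gives the axial 3β-alcohol (3S), while the hindered cross-conjugated dienone and the esters do not react at −78 °C.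

Step 6
Reactants: 11 tert-butyl (3S,4R,5R,11R)-3,11-dihydroxy-8-oxoeremophila-6,9-dien-12-oate
Product: 12 tert-butyl (3S,4R,5R,11R)-3-acetoxy-11-hydroxy-8-oxoeremophila-6,9-dien-12-oate
Conditions: Ac2O (1.5 equiv), pyridine, DMAP (5 mol %), CH2Cl2, 0 °C to rt
Reagents that add atoms: acetic anhydride, CC(=O)OC(C)=O
Why: DMAP-catalysed acetylation takes the secondary C3 alcohol far faster than the tertiary α-ester carbinol at C11, and no stereocentre is touched.

Step 7
Reactants: 12 tert-butyl (3S,4R,5R,11R)-3-acetoxy-11-hydroxy-8-oxoeremophila-6,9-dien-12-oate; 13 (R)-2-methylbutanoic acid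
Product: 15 tert-butyl (3S,4R,5R,11R)-3-acetoxy-11-[(2R)-2-methylbutanoyloxy]-8-oxoeremophila-6,9-dien-12-oate, via (R)-2-methylbutanoic anhydride 14 (not isolated)
Conditions: 13 (2.4 equiv), DCC (1.2 equiv), CH2Cl2, rt, filter; then 12, Sc(OTf)3 (5 mol %), MeCN, −20 to 0 °C
Reagents that add atoms: none
Why: Lewis-acid-catalysed acylation of a tertiary alcohol with a symmetric anhydride needs no amine base, so no ketene forms and the purchased 2R centre is carried over unchanged, while C11 reacts at oxygen only and keeps its configuration.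

Step 8
Reactants: 15 tert-butyl (3S,4R,5R,11R)-3-acetoxy-11-[(2R)-2-methylbutanoyloxy]-8-oxoeremophila-6,9-dien-12-oate
Product: 16 (3S,4R,5R,11R)-3-acetoxy-11-[(2R)-2-methylbutanoyloxy]-8-oxoeremophila-6,9-dien-12-oic acid (CNP0278920.1)
Conditions: TFA/CH2Cl2 (1:4), 0 °C, 1–2 h
Reagents that add atoms: none
Why: Acidolysis of the tert-butyl ester (E1 loss of isobutene) leaves the acetate and the 2-methylbutanoate intact, and the short cold exposure on an electron-poor dienone avoids dienone–phenol rearrangement.

## Compound list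
1 | tert-butyl pyruvate | CC(=O)C(=O)OC(C)(C)C | starting material
2 | (E)-3-methylpent-3-en-1-yne | C#C/C(C)=C/C | starting material
3 | tert-butyl (2R,5E)-2-hydroxy-2,5-dimethylhept-5-en-3-ynoate | O[C@@](C)(C(=O)OC(C)(C)C)C#C/C(C)=C/C | intermediate
4 | tert-butyl (2S,3Z,5E)-2-hydroxy-2,5-dimethyl-3-(tributylstannyl)hepta-3,5-dienoate | O[C@@](C)(C(=O)OC(C)(C)C)/C([Sn](CCCC)(CCCC)CCCC)=C/C(C)=C/C | intermediate
5 | 2-(furan-2-yl)acetic acid | OC(=O)Cc1ccco1 | starting material
6 | 2-(furan-2-yl)acetyl chloride | ClC(=O)Cc1ccco1 | intermediate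
7 | tert-butyl (2R,3Z,5E)-3-[2-(furan-2-yl)acetyl]-2-hydroxy-2,5-dimethylhepta-3,5-dienoate | O[C@@](C)(C(=O)OC(C)(C)C)/C(C(=O)Cc1ccco1)=C/C(C)=C/C | intermediate
8 | tert-butyl (3R,4R,5R,10S,11R)-3,10-epoxy-11-hydroxy-8-oxoeremophila-1,6-dien-12-oate (oxa-bridge α, both methyls β) | O=C1C[C@]23O[C@H](C=C2)[C@H](C)[C@@]3(C)C=C1[C@@](C)(O)C(=O)OC(C)(C)C | intermediate
9 | tert-butyl (3R,4R,5R,11R)-3,11-dihydroxy-8-oxoeremophila-1,6,9-trien-12-oate (3α-OH) | O=C1C=C2C=C[C@@H](O)[C@H](C)[C@@]2(C)C=C1[C@@](C)(O)C(=O)OC(C)(C)C | intermediate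
10 | tert-butyl (4R,5R,11R)-11-hydroxy-3,8-dioxoeremophila-6,9-dien-12-oate | O=C1C=C2CCC(=O)[C@H](C)[C@@]2(C)C=C1[C@@](C)(O)C(=O)OC(C)(C)C | intermediate
11 | tert-butyl (3S,4R,5R,11R)-3,11-dihydroxy-8-oxoeremophila-6,9-dien-12-oate (3β-OH) | O=C1C=C2CC[C@H](O)[C@H](C)[C@@]2(C)C=C1[C@@](C)(O)C(=O)OC(C)(C)C | intermediate
12 | tert-butyl (3S,4R,5R,11R)-3-acetoxy-11-hydroxy-8-oxoeremophila-6,9-dien-12-oate | O=C1C=C2CC[C@H](OC(C)=O)[C@H](C)[C@@]2(C)C=C1[C@@](C)(O)C(=O)OC(C)(C)C | intermediate
13 | (R)-2-methylbutanoic acid | CC[C@@H](C)C(=O)O | starting material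
14 | (R)-2-methylbutanoic anhydride | CC[C@@H](C)C(=O)OC(=O)[C@H](C)CC | intermediate
15 | tert-butyl (3S,4R,5R,11R)-3-acetoxy-11-[(2R)-2-methylbutanoyloxy]-8-oxoeremophila-6,9-dien-12-oate | O=C1C=C2CC[C@H](OC(C)=O)[C@H](C)[C@@]2(C)C=C1[C@@](C)(OC(=O)[C@H](C)CC)C(=O)OC(C)(C)C | intermediate
16 | (3S,4R,5R,11R)-3-acetoxy-11-[(2R)-2-methylbutanoyloxy]-8-oxoeremophila-6,9-dien-12-oic acid | CC[C@@H](C)C(=O)O[C@@](C)(C(=O)O)C1=C[C@@]2(C)C(=CC1=O)CC[C@H](OC(C)=O)[C@@H]2C | target

## Step count and main risks
Total step count: 8. Longest linear sequence: 8 (1 or 2 through to 16).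

**Step 4 is the most likely to fail.**
- The cycloadduct carries two adjacent fully substituted carbons, so it is probably uphill in energy.
- Facial control by the counter-anion is unproven.
- The furan C3 position could instead add to C6 in a Friedel–Crafts/Michael sense.
- C11 is too remote to help with facial selectivity.

The fallback sets out from 7 and comes back at 10. It replaces asymmetric catalysis by a resolution with recycling. Stoichiometric Me2AlCl in CH2Cl2 at −78 °C drives the furan Diels–Alder equilibrium to the aluminium-bound adducts. Compound 8 and its core-epimeric diastereomer tert-butyl (3S,4S,5S,10R,11R)-3,10-epoxy-11-hydroxy-8-oxoeremophila-1,6-dien-12-oate F1 are then isolated and separated by chromatography, with C11 serving as the internal resolving centre. F1 is reverted to 7 by gentle heating (retro-Diels–Alder) and resubmitted. Pure 8 is opened and isomerised with DBU to give 10.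

**Step 3 is the second risk.** The stannane is flanked by a quaternary carbinol, so transmetalation may lose out to protodestannylation. The fallback sets out from 4 and comes back at 7.
- Tin–iodine exchange (I2, CH2Cl2, 0 °C) gives tert-butyl (2S,3Z,5E)-2-hydroxy-3-iodo-2,5-dimethylhepta-3,5-dienoate F2.
- Nozaki–Hiyama–Kishi addition of F2 to 2-(furan-2-yl)acetaldehyde (CrCl2, cat. NiCl2, DMF) gives tert-butyl (2R,3E,5E)-3-[2-(furan-2-yl)-1-hydroxyethyl]-2-hydroxy-2,5-dimethylhepta-3,5-dienoate F3 as a carbinol mixture.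
- Dess–Martin oxidation of the secondary alcohol in F3 delivers 7.

**Step 7 is the third risk.** The C11 alcohol is tertiary and crowded, and forcing conditions endanger the tert-butyl ester or the α-centre of the acyl donor. The fallback sets out from 12 and comes back at 16, and it reverses the order of the last two operations. TFA first frees (3S,4R,5R,11R)-3-acetoxy-11-hydroxy-8-oxoeremophila-6,9-dien-12-oic acid F4. F4 is then warmed with (R)-2-methylbutanoyl chloride without base. The mixed anhydride formed at the carboxyl group passes the acyl group to the neighbouring hydroxyl through a five-membered transition state. Aqueous work-up hydrolyses any remaining anhydride to give 16.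

## Further compounds
F1 | step 4 | tert-butyl (3S,4S,5S,10R,11R)-3,10-epoxy-11-hydroxy-8-oxoeremophila-1,6-dien-12-oate | O=C1C[C@@]23O[C@@H](C=C2)[C@@H](C)[C@]3(C)C=C1[C@@](C)(O)C(=O)OC(C)(C)C
F2 | step 3 | tert-butyl (2S,3Z,5E)-2-hydroxy-3-iodo-2,5-dimethylhepta-3,5-dienoate | O[C@@](C)(C(=O)OC(C)(C)C)/C(I)=C/C(C)=C/C
F3 | step 3 | tert-butyl (2R,3E,5E)-3-[2-(furan-2-yl)-1-hydroxyethyl]-2-hydroxy-2,5-dimethylhepta-3,5-dienoate | O[C@@](C)(C(=O)OC(C)(C)C)/C(C(O)Cc1ccco1)=C/C(C)=C/C
F4 | step 7 | (3S,4R,5R,11R)-3-acetoxy-11-hydroxy-8-oxoeremophila-6,9-dien-12-oic acid | O=C1C=C2CC[C@H](OC(C)=O)[C@H](C)[C@@]2(C)C=C1[C@@](C)(O)C(=O)O
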